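**Retrosynthetic overview**
- Last bond set: the exocyclic C20=C21 alkene, by vinylogous aldol addition and elimination between the C5 anion of bought methyl 3-methyltetronate and an α-methyl aldehyde; the free tetronic acid is released by O-demethylation at the very end.
- Key disconnection C13–C15 (sp2–sp3): a light-driven, nickel-catalysed union of a (Z)-alkenyl iodide (furan side) with a primary alkyl pinacol boronate (stereocenter side); retention of the iodide geometry gives the 12Z alkene.
- The alkyl boronate comes from the bromo ester of the Roche ester series, which brings C18, by photochemical radical addition to vinyl-Bpin (C16–C17).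
- The alkenyl iodide comes from geranyl acetate, which brings the 7E alkene: selective ozonolysis, Stork–Zhao iodo-olefination (12Z), then copper-catalysed coupling with 3-furylmethyl Grignard (C5–C6).
- Rings: the furan and the butenolide are both bought intact; no ring is formed in the route.

Atom labels used below: C5 is the CH2 on the furan; C7=C8 (E, methyl on C8); C12=C13 (Z, methyl on C13); C15–C17 are the three CH2 groups; C18 is the stereocenter; C20=C21 is the exocyclic alkene (C21 is ring C5 of the butenolide).

Assumption: 3-(chloromethyl)furan and 4-methoxy-3-methylfuran-2(5H)-one are taken as catalogue compounds, and the commercial methyl (2R)-3-bromo-2-methylpropanoate supplies the only stereocenter.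

**Step 1**
Reactants: 1 geranyl acetate [(2E)-3,7-dimethylocta-2,6-dien-1-yl acetate]
Product: 3 (2E)-3-methyl-6-oxohex-2-en-1-yl acetate, via secondary ozonide 2 (not isolated)
Conditions: O3 (1.0 equiv), CH2Cl2, −78 °C; then Me2S, −78 °C → rt
Reagents that add atoms: ozone, [O-][O+]=O
Why: Chemoselective ozonolysis: one equivalent of ozone cleaves the electron-rich 6,7-alkene because the 2,3-alkene is deactivated by the allylic acetate, and Me2S reduces ozonide 2 to the aldehyde with the E alkene untouched.

**Step 2**
Reactants: 3 (2E)-3-methyl-6-oxohex-2-en-1-yl acetate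
Product: 4 (2E,6Z)-7-iodo-3-methylocta-2,6-dien-1-yl acetate
Conditions: EtPPh3I, n-BuLi, THF, rt; I2, −78 °C; NaN(SiMe3)2, −20 °C; then 3, −78 °C
Reagents that add atoms: ethyltriphenylphosphonium iodide, CC[P+](c1ccccc1)(c1ccccc1)c1ccccc1.[I-]; iodine, [I][I]
Why: Stork–Zhao-type Wittig olefination with the α-iodo ylide (1-iodoethylidene)triphenylphosphorane made in situ gives the (Z)-2-iodoalk-2-ene (iodine cis to the chain, typically ≥10:1) at −78 °C, where the acetate is inert.

**Step 3**
Reactants: 4 (2E,6Z)-7-iodo-3-methylocta-2,6-dien-1-yl acetate; 5 3-(chloromethyl)furan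
Product: 7 3-[(3E,7Z)-8-iodo-4-methylnona-3,7-dien-1-yl]furan, via (furan-3-ylmethyl)magnesium chloride 6 (not isolated)
Conditions: 5, Mg, THF, 0 °C → rt; then 4, Li2CuCl4 (3 mol %), THF, −30 → 0 °C
Reagents that add atoms: none
Why: Fouquet–Schlosser-type Li2CuCl4-catalysed coupling of the primary allylic acetate with Grignard reagent 6 occurs at the α-carbon with retention of the E alkene (γ-attack would build a quaternary carbon) and is far faster than any reaction of the Grignard reagent with the alkenyl iodide at these temperatures.

**Step 4**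
Reactants: 8 methyl (2R)-3-bromo-2-methylpropanoate; 9 vinylboronic acid pinacol ester (4,4,5,5-tetramethyl-2-vinyl-1,3,2-dioxaborolane)
Product: 10 methyl (2S)-2-methyl-5-(4,4,5,5-tetramethyl-1,3,2-dioxaborolan-2-yl)pentanoate
Conditions: (Me3Si)3SiH (1.3 equiv), 9 (3 equiv), Ir[dF(CF3)ppy]2(dtbbpy)PF6 (1 mol %), DME, 450 nm LEDs, 25 °C
Reagents that add atoms: none
Why: Photoredox-initiated silyl-radical bromine abstraction gives the primary radical •CH2CH(CH3)CO2Me, which adds to the terminal carbon of 9 (Giese-type addition, α-boryl radical stabilised by boron) and is quenched by hydrogen transfer from the silane; the bought stereocenter is β to the radical and untouched (R becomes S only through the change of CIP priorities).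

**Step 5**
Reactants: 10 methyl (2S)-2-methyl-5-(4,4,5,5-tetramethyl-1,3,2-dioxaborolan-2-yl)pentanoate; 7 3-[(3E,7Z)-8-iodo-4-methylnona-3,7-dien-1-yl]furan
Product: 11 methyl (2S,6Z,10E)-13-(furan-3-yl)-2,6,10-trimethyltrideca-6,10-dienoate
Conditions: 10 (1.5 equiv), morpholine (2.5 equiv), 4CzIPN (3 mol %), NiCl2(dme) (5 mol %), dtbbpy (5 mol %), DMA, 450 nm LEDs, 25 °C
Reagents that add atoms: none
Why: Proposed new method: a photochemical nickel-catalysed deborylative sp3–sp2 coupling in which excited 4CzIPN oxidises morpholine to its N-centred radical (fast deprotonation of the aminium ion by excess morpholine keeps it from adding to the alkenes), this radical attacks the vacant boron orbital of 10 and expels the primary C15 radical, and the alkenylnickel iodide formed by stereoretentive oxidative addition of zerovalent nickel into the C–I bond of 7 captures that radical and reductively eliminates from trivalent nickel to form C13–C15 with the Z geometry intact (the unconjugated alkenes lie far above the triplet energy of the photocatalyst, so no light-driven E/Z scrambling is expected); the closest known reaction type is the amine-mediated photoredox/nickel coupling of alkyl pinacol boronates with aryl halides, and the untested element is an unactivated trisubstituted (Z)-alkenyl iodide as electrophile, while C18 is remote from the radical site.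

**Step 6**
Reactants: 11 methyl (2S,6Z,10E)-13-(furan-3-yl)-2,6,10-trimethyltrideca-6,10-dienoate
Product: 13 (2S,6Z,10E)-13-(furan-3-yl)-2,6,10-trimethyltrideca-6,10-dienal, via diisobutylaluminium hemiacetal 12 (not isolated)
Conditions: iBu2AlH (1.1 equiv), CH2Cl2, −78 °C; aq. potassium sodium tartrate (KNaC4H4O6); crude aldehyde used at once
Reagents that add atoms: none
Why: Partial ester reduction: at −78 °C the reaction stops at the tetrahedral aluminium hemiacetal 12, which releases the aldehyde only on work-up, so the α-stereocenter never meets base and is carried forward without chromatography.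

**Step 7**
Reactants: 13 (2S,6Z,10E)-13-(furan-3-yl)-2,6,10-trimethyltrideca-6,10-dienal; 14 4-methoxy-3-methylfuran-2(5H)-one
Product: 18 (5Z)-5-[(2S,6Z,10E)-13-(furan-3-yl)-2,6,10-trimethyltrideca-6,10-dien-1-ylidene]-4-methoxy-3-methylfuran-2(5H)-one, via 5-lithio-4-methoxy-3-methylfuran-2(5H)-one 15 (not isolated), via lithium aldolate 16 (not isolated), via aldol mesylate 17 (not isolated)
Conditions: 14, LiN(iPr)2, THF, −78 °C; then 13; then MsCl, −78 → 0 °C; then DBU, 0 °C → rt
Reagents that add atoms: none
Why: Vinylogous aldol addition of the C5 lithium dienolate of the methyl tetronate to the aldehyde, mesylation of the aldolate and E1cB elimination with DBU give the thermodynamically preferred (Z)-ylidene (chain syn to the ring oxygen, away from the 4-OMe group); the transient carbinol and ring C5 centers of 16 and 17 are destroyed in the elimination and C18 is not deprotonated under these conditions.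

**Step 8**
Reactants: 18 (5Z)-5-[(2S,6Z,10E)-13-(furan-3-yl)-2,6,10-trimethyltrideca-6,10-dien-1-ylidene]-4-methoxy-3-methylfuran-2(5H)-one
Product: 20 (5Z)-5-[(2S,6Z,10E)-13-(furan-3-yl)-2,6,10-trimethyltrideca-6,10-dien-1-ylidene]-4-hydroxy-3-methylfuran-2(5H)-one, via lithium tetronate salt 19 (not isolated)
Conditions: LiCl (10 equiv), DMF, 70 °C; then 1 M HCl
Reagents that add atoms: none
Why: Krapcho-type SN2 O-demethylation of the vinylogous methyl ester by chloride is driven by formation of the stabilised tetronate anion and touches neither the furan, the three alkenes nor C18; acidification gives the free tetronic acid.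

**Compound list**
1 | geranyl acetate, (2E)-3,7-dimethylocta-2,6-dien-1-yl acetate | CC(C)=CCC/C(C)=C/COC(C)=O | starting material
2 | secondary ozonide, (2E)-5-(5,5-dimethyl-1,2,4-trioxolan-3-yl)-3-methylpent-2-en-1-yl acetate (racemic at the ring carbon) | CC1(C)OOC(CC/C(C)=C/COC(C)=O)O1 | intermediate
3 | (2E)-3-methyl-6-oxohex-2-en-1-yl acetate | O=CCC/C(C)=C/COC(C)=O | intermediate
4 | (2E,6Z)-7-iodo-3-methylocta-2,6-dien-1-yl acetate | I/C(C)=C\CC/C(C)=C/COC(C)=O | intermediate
5 | 3-(chloromethyl)furan | ClCc1ccoc1 | starting material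
6 | (furan-3-ylmethyl)magnesium chloride | Cl[Mg]Cc1ccoc1 | intermediate
7 | 3-[(3E,7Z)-8-iodo-4-methylnona-3,7-dien-1-yl]furan | I/C(C)=C\CC/C(C)=C/CCc1ccoc1 | intermediate
8 | methyl (2R)-3-bromo-2-methylpropanoate | COC(=O)[C@@H](C)CBr | starting material
9 | vinylboronic acid pinacol ester, 4,4,5,5-tetramethyl-2-vinyl-1,3,2-dioxaborolane | C=CB1OC(C)(C)C(C)(C)O1 | starting material
10 | methyl (2S)-2-methyl-5-(4,4,5,5-tetramethyl-1,3,2-dioxaborolan-2-yl)pentanoate | COC(=O)[C@@H](C)CCCB1OC(C)(C)C(C)(C)O1 | intermediate
11 | methyl (2S,6Z,10E)-13-(furan-3-yl)-2,6,10-trimethyltrideca-6,10-dienoate | COC(=O)[C@@H](C)CCC/C(C)=C\CC/C(C)=C/CCc1ccoc1 | intermediate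
12 | diisobutylaluminium hemiacetal of 11 (O-Al(iBu)2 and OMe on the former ester carbon, epimer mixture there) | COC(O[Al](CC(C)C)CC(C)C)[C@@H](C)CCC/C(C)=C\CC/C(C)=C/CCc1ccoc1 | intermediate
13 | (2S,6Z,10E)-13-(furan-3-yl)-2,6,10-trimethyltrideca-6,10-dienal | O=C[C@@H](C)CCC/C(C)=C\CC/C(C)=C/CCc1ccoc1 | intermediate
14 | 4-methoxy-3-methylfuran-2(5H)-one | COC1=C(C)C(=O)OC1 | starting material
15 | 5-lithio-4-methoxy-3-methylfuran-2(5H)-one (lithium dienolate drawn as the C5-lithio form) | COC1=C(C)C(=O)OC1[Li] | intermediate
16 | lithium alkoxide of 5-[(2S,6Z,10E)-13-(furan-3-yl)-1-hydroxy-2,6,10-trimethyltrideca-6,10-dien-1-yl]-4-methoxy-3-methylfuran-2(5H)-one (epimer mixture at the carbinol carbon and ring C5) | COC1=C(C)C(=O)OC1C(O[Li])[C@@H](C)CCC/C(C)=C\CC/C(C)=C/CCc1ccoc1 | intermediate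
17 | methanesulfonate of the aldol (same skeleton as 16, OMs in place of OLi, epimer mixture) | COC1=C(C)C(=O)OC1C(OS(C)(=O)=O)[C@@H](C)CCC/C(C)=C\CC/C(C)=C/CCc1ccoc1 | intermediate
18 | (5Z)-5-[(2S,6Z,10E)-13-(furan-3-yl)-2,6,10-trimethyltrideca-6,10-dien-1-ylidene]-4-methoxy-3-methylfuran-2(5H)-one | CC1=C(OC)/C(=C/[C@@H](C)CCC/C(C)=C\CC/C(C)=C/CCc2ccoc2)OC1=O | intermediate
19 | lithium salt (4-O-lithium tetronate) of 20 | CC1=C(O[Li])/C(=C/[C@@H](C)CCC/C(C)=C\CC/C(C)=C/CCc2ccoc2)OC1=O | intermediate
20 | (5Z)-5-[(2S,6Z,10E)-13-(furan-3-yl)-2,6,10-trimethyltrideca-6,10-dien-1-ylidene]-4-hydroxy-3-methylfuran-2(5H)-one (CNP0168546.4) | CC1=C(O)/C(=C/[C@@H](C)CCC/C(C)=C\CC/C(C)=C/CCc2ccoc2)OC1=O | target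

**Step count**
Total: 8 steps. Longest linear sequence: 7 steps (steps 1, 2, 3, 5, 6, 7, 8 from geranyl acetate); step 4 is a one-step branch.

**Steps most likely to fail, with fallbacks**

Step 5 (the proposed new coupling) is the most uncertain. Nickel-mediated C–N coupling of morpholine with the alkenyl iodide, or slow radical release from the primary boronate, could erode the yield. The fallback uses known two-electron chemistry. It sets out from 10 and comes back to the route at 11. Boronate 10 is treated with KHF2 in MeOH/H2O to give potassium trifluoro[(4S)-5-methoxy-4-methyl-5-oxopentyl]borate F1. F1 is then coupled with 7 under Suzuki–Miyaura conditions for primary alkyltrifluoroborates (PdCl2(dppf), Cs2CO3, toluene/H2O, 80 °C), which proceeds through zerovalent palladium with retention of the iodide geometry and delivers 11.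

Step 3 carries the risk that the Grignard reagent attacks the acetate carbonyl or the alkenyl iodide instead of displacing the acetate. The fallback attaches the furan before the iodide exists. It sets out from 3 and comes back at 7. Aldehyde 3 is converted with HC(OMe)3 and catalytic pyridinium p-toluenesulfonate in MeOH into (2E)-6,6-dimethoxy-3-methylhex-2-en-1-yl acetate F2. F2 is coupled with Grignard reagent 6 under Li2CuCl4 catalysis to give 3-[(3E)-7,7-dimethoxy-4-methylhept-3-en-1-yl]furan F3. Mild hydrolysis (oxalic acid on wet silica, CH2Cl2) releases (4E)-7-(furan-3-yl)-4-methylhept-4-enal F4. F4 is then taken through the Stork–Zhao iodo-olefination of step 2 to give 7.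

Step 4 may suffer from simple reduction of the bromide by the silane or from telomerisation of vinyl-Bpin. The fallback replaces the radical addition by organozinc chemistry. It sets out from 8 and comes back at 10. Bromide 8 is inserted with Zn dust and LiCl in THF to give [(2R)-3-methoxy-2-methyl-3-oxopropyl]zinc bromide F5. Negishi coupling of F5 with vinyl bromide (Pd(PPh3)4, THF) gives methyl (2S)-2-methylpent-4-enoate F6. Anti-Markovnikov hydroboration of F6 with pinacolborane ([Ir(cod)Cl]2 with bis(diphenylphosphino)methane, CH2Cl2, rt) gives 10.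

**Further compounds**
F1 | step 5 | potassium trifluoro[(4S)-5-methoxy-4-methyl-5-oxopentyl]borate | COC(=O)[C@@H](C)CCC[B-](F)(F)F.[K+]
F2 | step 3 | (2E)-6,6-dimethoxy-3-methylhex-2-en-1-yl acetate | COC(OC)CC/C(C)=C/COC(C)=O
F3 | step 3 | 3-[(3E)-7,7-dimethoxy-4-methylhept-3-en-1-yl]furan | COC(OC)CC/C(C)=C/CCc1ccoc1
F4 | step 3 | (4E)-7-(furan-3-yl)-4-methylhept-4-enal | O=CCC/C(C)=C/CCc1ccoc1
F5 | step 4 | [(2R)-3-methoxy-2-methyl-3-oxopropyl]zinc bromide | COC(=O)[C@@H](C)C[Zn]Br
F6 | step 4 | methyl (2S)-2-methylpent-4-enoate | COC(=O)[C@@H](C)CC=C
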